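**Retrosynthetic overview**
1. Target 11 is the centrosymmetric head-to-tail cyclobutane dimer (α-truxillic array, r-1,c-2,t-3,t-4). Both N-acyl-5,6-dihydropyridin-2(1H)-one rings are disconnected at the same time (two-directional), each at C2–C3 and at N1–C6.
2. Enabling feature: each imide nitrogen lies between the exocyclic cyclobutyl C=O and the lactam C2=O, so the O=C–N–C2=O triad is a latent acyl isocyanate. Ring atoms C3=C4–C5–C6 form a (Z)-but-1-ene-1,4-diyl unit that can be nucleophilic at C3 (alkenyl–Mg) and electrophilic at C6 (C–Br). The inversion centre of the cyclobutane makes both ends identical.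
3. Precursors: bis(acyl isocyanate) 4 (from diacid 2 via bis(acyl chloride) 3 and AgOCN) and two equivalents of (Z)-4-bromo-1-iodobut-1-ene 8 (three steps from but-3-yn-1-ol 5).
4. Diacid 2 arises from solid-state head-to-tail [2+2] photodimerization of (E)-3,4,5-trimethoxycinnamic acid 1. This sets all four stereocentres before any photolabile unsaturated lactam is present.
5. Ring order: the cyclobutane first (step 1), then both dihydropyridinone rings together in the last step (step 7).

Key step: step 7

Assumption: crystalline 1 is taken to adopt, or to be obtainable by recrystallization in, the α-type antiparallel head-to-tail packing common among alkoxycinnamic acids; the target is centrosymmetric and achiral, so only relative configuration has to be controlled.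

**Step 1**
Reactants: 1 (E)-3,4,5-trimethoxycinnamic acid (two molecules)
Product: 2 (1α,2α,3β,4β)-2,4-bis(3,4,5-trimethoxyphenyl)cyclobutane-1,3-dicarboxylic acid (aryl groups mutually trans, carboxyl groups mutually trans, each carboxyl cis to one neighbouring aryl and trans to the other; centrosymmetric)
Conditions: finely ground crystals as a thin layer or stirred aqueous slurry, hν (medium-pressure Hg lamp, Pyrex, λ > 300 nm), rt; trituration to remove unreacted 1
Reagents that add atoms: none
Why: In this topochemical solid-state [2+2] photocycloaddition, inversion-related antiparallel pairs of E-alkenes should join head-to-tail with retention of both alkene geometries, which sets all four stereocentres at once as the α-truxillic array.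

**Step 2**
Reactants: 2 diacid
Product: 3 (1α,2α,3β,4β)-2,4-bis(3,4,5-trimethoxyphenyl)cyclobutane-1,3-dicarbonyl dichloride
Conditions: (COCl)2, DMF (cat.), CH2Cl2, 0 °C to rt; evaporation
Reagents that add atoms: oxalyl chloride, O=C(Cl)C(=O)Cl
Why: Vilsmeier-type activation converts both acids into acyl chlorides without any base, so the carbonyl-bearing stereocentres cannot epimerize through an enolate or a ketene.

**Step 3**
Reactants: 3 bis(acyl chloride)
Product: 4 (1α,2α,3β,4β)-2,4-bis(3,4,5-trimethoxyphenyl)cyclobutane-1,3-dicarbonyl diisocyanate
Conditions: AgOCN (dried), toluene, 80 °C, dark, argon; filtration through Celite, concentration, used at once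
Reagents that add atoms: silver cyanate, [Ag+].[O-]C#N
Why: Acyl chloride/silver cyanate metathesis is the classical acyl isocyanate synthesis, is driven by precipitation of AgCl, delivers the N-acylated cyanate, and runs under neutral conditions that leave the stereocentres untouched.

**Step 4**
Reactants: 5 but-3-yn-1-ol
Product: 6 4-iodobut-3-yn-1-ol
Conditions: N-iodosuccinimide, AgNO3 (cat.), acetone, rt, dark
Reagents that add atoms: N-iodosuccinimide, O=C1CCC(=O)N1I
Why: Silver-catalysed electrophilic iodination of a terminal alkyne proceeds through the silver acetylide and does not touch the primary alcohol.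

**Step 5**
Reactants: 6 4-iodobut-3-yn-1-ol
Product: 7 (Z)-4-iodobut-3-en-1-ol
Conditions: 2-nitrobenzenesulfonyl hydrazide (NBSH), THF/i-PrOH, rt, dark
Reagents that add atoms: none
Why: In this diimide reduction, concerted syn delivery of two hydrogens to the iodoalkyne should give the Z-alkenyl iodide without cleaving the C–I bond, and over-reduction is held back by the stoichiometry.

**Step 6**
Reactants: 7 (Z)-4-iodobut-3-en-1-ol
Product: 8 (Z)-4-bromo-1-iodobut-1-ene
Conditions: CBr4, PPh3, CH2Cl2, 0 °C
Reagents that add atoms: carbon tetrabromide, BrC(Br)(Br)Br
Why: The Appel reaction replaces the primary hydroxyl by bromide through SN2 attack on the alkoxyphosphonium ion under neutral conditions, so the Z-alkenyl iodide keeps its geometry.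

**Step 7**
Reactants: 4 bis(acyl isocyanate); 8 (Z)-4-bromo-1-iodobut-1-ene (two equivalents)
Product: 11 piplartine-dimer A, via alkenylmagnesium chloride 9 (not isolated), via bis(magnesium imide) salt 10 (not isolated)
Conditions: 8, i-PrMgCl·LiCl (titrated, one per C–I), THF, −25 °C; cool to −78 °C, slow addition of 4 in THF; then DMPU, Bu4NI (cat.), warm to 40 °C; aq NH4Cl
Reagents that add atoms: none
Why: Proposed new method: iodine–magnesium exchange on 8 proceeds with retention to give the configurationally stable (Z)-alkenylmagnesium 9, a 1,4-amphoteric C4 unit whose sp2 carbon adds to the central carbon of each N=C=O group of 4 (lactam C3–C2 bond) to give the O,O-chelated bis(imide) salt 10, whose nitrogen then displaces the primary bromide on warming in THF/DMPU (C6–N1 bond), so that a formal anionic [4+2] annulation runs at both ends of the core in one operation and forms four bonds and two rings. The closest known reaction types are the addition of Grignard reagents to isocyanates and acyl isocyanates to give amides and imides, the Gabriel-type N-alkylation of imide anions, and the closure of ω-halo amide anions to piperidinones; their merger on an acyl isocyanate with an alkenyl C4 reagent is the untested part. Each dihydropyridinone ring closes in the 6-exo-tet mode, which is possible only because the Z geometry carried by 9 places C2 and C5 on the same side of the C3=C4 bond. No stereocentre is created, and the four cyclobutane centres from step 1 should be preserved because the isocyanate is consumed by addition at −78 °C faster than it can be deprotonated and because 10 is already anionic, so the strongest base present during ring closure is the weakly basic imide anion itself. Site selectivity for the isocyanate carbon over the exocyclic acyl carbon rests on the higher electrophilicity of the cumulene carbon and on the shielding of the acyl carbon by the two flanking aryl-bearing ring carbons. N- over O-alkylation is secured by magnesium chelation of both carbonyl oxygens, by the soft bromide/iodide leaving group, and by halide-mediated reopening of any cyclic imidate, which should drain material to the more stable N-alkyl imide.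

**Compound list**
1 | (E)-3,4,5-trimethoxycinnamic acid | COc1cc(/C=C/C(=O)O)cc(OC)c1OC | starting material
2 | (1α,2α,3β,4β)-2,4-bis(3,4,5-trimethoxyphenyl)cyclobutane-1,3-dicarboxylic acid | COc1cc([C@H]2[C@H](C(=O)O)[C@H](c3cc(OC)c(OC)c(OC)c3)[C@H]2C(=O)O)cc(OC)c1OC | intermediate
3 | (1α,2α,3β,4β)-2,4-bis(3,4,5-trimethoxyphenyl)cyclobutane-1,3-dicarbonyl dichloride | COc1cc([C@H]2[C@H](C(=O)Cl)[C@H](c3cc(OC)c(OC)c(OC)c3)[C@H]2C(=O)Cl)cc(OC)c1OC | intermediate
4 | (1α,2α,3β,4β)-2,4-bis(3,4,5-trimethoxyphenyl)cyclobutane-1,3-dicarbonyl diisocyanate | COc1cc([C@H]2[C@H](C(=O)N=C=O)[C@H](c3cc(OC)c(OC)c(OC)c3)[C@H]2C(=O)N=C=O)cc(OC)c1OC | intermediate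
5 | but-3-yn-1-ol | C#CCCO | starting material
6 | 4-iodobut-3-yn-1-ol | OCCC#CI | intermediate
7 | (Z)-4-iodobut-3-en-1-ol | OCC/C=C\I | intermediate
8 | (Z)-4-bromo-1-iodobut-1-ene | BrCC/C=C\I | intermediate
9 | (Z)-4-bromobut-1-enylmagnesium chloride (LiCl complex) | BrCC/C=C\[Mg]Cl | intermediate
10 | bis(chloromagnesium) salt of the bis[(Z)-5-bromopent-2-enoyl] imide of the α-truxillic core | COc1cc([C@H]2[C@H](C(=O)N([Mg]Cl)C(=O)/C=C\CCBr)[C@H](c3cc(OC)c(OC)c(OC)c3)[C@H]2C(=O)N([Mg]Cl)C(=O)/C=C\CCBr)cc(OC)c1OC | intermediate
11 | piplartine-dimer A, 1,1'-{[(1α,2α,3β,4β)-2,4-bis(3,4,5-trimethoxyphenyl)cyclobutane-1,3-diyl]dicarbonyl}bis(5,6-dihydropyridin-2(1H)-one) | COc1cc([C@H]2[C@H](C(=O)N3CCC=CC3=O)[C@H](c3cc(OC)c(OC)c(OC)c3)[C@H]2C(=O)N2CCC=CC2=O)cc(OC)c1OC | target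

**Step count**
Total step count: 7.
Longest linear sequence: 4 steps (1 → 2 → 3 → 4 → 11, or 5 → 6 → 7 → 8 → 11).

**Steps most likely to fail**

Step 7 (proposed new method).
- What may go wrong:
  - alkylation of the ambident imide anion at oxygen;
  - attack of the alkenylmagnesium at the exocyclic acyl carbon;
  - chain growth by addition of the imide anion to unreacted isocyanate;
  - self-alkylation of the C4 reagent to cyclobutene before it is used;
  - loss of configuration next to the carbonyl groups.
- Fallback (known chemistry): it sets out from 3 and returns to the route at 11. Commercial 5,6-dihydropyridin-2(1H)-one (O=C1C=CCCN1) is deprotonated with n-BuLi in THF at −78 °C to give N-lithio-5,6-dihydropyridin-2(1H)-one F1. Two equivalents of F1 are acylated by 3 at −78 °C, the standard N-acylation of a lactam anion by an acyl chloride. The preformed rings are thus attached instead of being built on the core.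

Step 1.
- What may go wrong: the crystal packing may hold the alkenes too far apart or parallel head-to-head, which leads to no reaction or to the wrong regiochemistry. The lattice may also collapse at partial conversion.
- Fallback: it sets out from 1 and returns at 2, moving the dimerization into solution. Fischer esterification (MeOH, H2SO4 cat.) gives methyl (E)-3,4,5-trimethoxycinnamate F2. Concentrated F2 is irradiated in CH2Cl2 in the presence of BF3·OEt2. In this Lewis-acid-catalysed cinnamate photodimerization the excited ester–BF3 complex pairs with free ester in the syn head-to-tail sense, which should favour dimethyl (1α,2α,3β,4β)-2,4-bis(3,4,5-trimethoxyphenyl)cyclobutane-1,3-dicarboxylate F3, separated from its isomers by chromatography. Mild saponification (LiOH, THF/H2O, rt, then acid) leads to 2.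

Step 3.
- What may go wrong:
  - silver-promoted ionization of the acyl chloride followed by ring closure onto the neighbouring electron-rich arene;
  - incomplete chloride/cyanate exchange at the hindered acyl carbon;
  - hydrolysis or self-condensation of the acyl isocyanate during handling.
- Fallback: it sets out from 3 and returns at 4, bringing in the nitrogen first and the isocyanate carbon afterwards. Ammonolysis (NH3 in dioxane, CH2Cl2, 0 °C) gives (1α,2α,3β,4β)-2,4-bis(3,4,5-trimethoxyphenyl)cyclobutane-1,3-dicarboxamide F4. F4 is heated with (COCl)2 in 1,2-dichloroethane, the primary amide/oxalyl chloride synthesis of acyl isocyanates, to give 4 without any silver salt.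

**Further compounds**
F1 | step 7 | N-lithio-5,6-dihydropyridin-2(1H)-one | [Li]N1CCC=CC1=O
F2 | step 1 | methyl (E)-3,4,5-trimethoxycinnamate | COC(=O)/C=C/c1cc(OC)c(OC)c(OC)c1
F3 | step 1 | dimethyl (1α,2α,3β,4β)-2,4-bis(3,4,5-trimethoxyphenyl)cyclobutane-1,3-dicarboxylate | COc1cc([C@H]2[C@H](C(=O)OC)[C@H](c3cc(OC)c(OC)c(OC)c3)[C@H]2C(=O)OC)cc(OC)c1OC
F4 | step 3 | (1α,2α,3β,4β)-2,4-bis(3,4,5-trimethoxyphenyl)cyclobutane-1,3-dicarboxamide | COc1cc([C@H]2[C@H](C(N)=O)[C@H](c3cc(OC)c(OC)c(OC)c3)[C@H]2C(N)=O)cc(OC)c1OC
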